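All runs come from a simulation on assumed constants; scatter was added.

In a closed flask of constant volume the charge stays on the books, so I keep a ledger of X, the one reagent charged and so the limiting reagent, in percent of what went in.

| setting | summer | dawn | flask |
|---|---|---|---|
| X | 0.54 M | 1.2 M | 0.80 M |
| remark | run made earlier | run made earlier |  |
| time |  |  | 15 d |

| run | time / d | J / % | Z / % | X / % |
|---|---|---|---|---|
| summer | 5.00 | 24.9 | 60.7 | 5.9 |
| summer | 10.0 | 28.3 | 57.7 | 5.8 |
| summer | 15.0 | 28.3 | 57.3 | 5.8 |
| summer | 20.0 | 27.9 | 57.8 | 6.0 |
| dawn | 2.50 | 18.3 | 65.8 | 6.2 |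
| dawn | 6.00 | 25.8 | 58.8 | 5.9 |
| dawn | 12.0 | 28.2 | 56.7 | 6.2 |
| dawn | 20.0 | 28.2 | 57.1 | 5.7 |

(standard deviation of a reading: 0.3 percentage points)

1. share of J in J plus Z at 15 min
2. share of J in J plus Z at 15 d

In the summer run at 15.0 d the entries are 5.8% as X, 57.3% as Z and 28.3% as J, and the books close with 8.60% that no peak shows. J and Z stop moving there, so I carry one quantity from that reading, 33.1%, the plateau share S, meaning J over J plus Z once the entries hold still. The dawn run, charged at 1.2 M against 0.54 M, reads 33.1% at 20.0 d, so I take S as independent of the charge.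

Next I let the gap between S and the share s shrink as exp(−λt), with λ a first-order constant and t the time. Assuming that the share s starts from zero, the dawn share of 21.8% at 2.50 d then gives λ = 0.429 d⁻¹. For this flask I reckon 0.148% at 15 min, though that is far before my earliest reading, and 33.0% at 15 d.

The forecast gives 0.15% and 33%, and says of the early value that “the high side stays open”.

The flask gives 2.30% at 15 min and 32.8% at 15 d.

    X ⇌ J (K = 4.90, k = 0.0590 h⁻¹)
    X ⇌ D (K = 1.50, k = 0.560 h⁻¹)
    X ⇌ Z (K = 10.0, k = 2.60 h⁻¹)

The plateau share S, read as 33.1% and a mark of thermodynamic control, stands beside this flask's 32.8% at 15 d and the 32.8% of the neighbour charged with 2.0 M of X. My early curve does not carry over, for this flask's share at 15 min stands above my 0.148%. X and Z relax with a half-life of 0.242 h by the step between them alone, shorter than the 0.407 d of X and J by theirs, and both are short against 15 d. The equilibrium constant of X to J over that of X to Z is 0.490, which, taken over one plus itself, is 32.9%.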